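**Retrosynthetic overview**
- The only ring, the oxane, is closed last: the C2–O1 bond is made by oxidative benzylic C–H etherification of an unprotected anti-(3S,5S)-1,7-diarylheptane-3,5-diol, through the ortho-quinone and para-quinone methide of ring A.
- The anti-diol comes from Noyori hydrogenation of the saturated 1,7-diarylheptane-3,5-dione; its two carbinol centres then fix C2 through an all-equatorial chair.
- The diketone comes from one hydrogenation (C=C plus three benzyl ethers) of the styryl diketone made by Pabon condensation of 3,4-bis(benzyloxy)-5-methoxybenzaldehyde with 6-[4-(benzyloxy)phenyl]hexane-2,4-dione.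
- These two pieces come from 5-hydroxyvanillin plus benzyl bromide, and from acetylacetone dianion plus 4-(benzyloxy)benzyl chloride.

Assumption: 3,4-dihydroxy-5-methoxybenzaldehyde (5-hydroxyvanillin) and 4-(benzyloxy)benzyl chloride are bought as catalogue compounds.

**Route**

Step 1
Reactants: 1 pentane-2,4-dione (acetylacetone); 2 1-(benzyloxy)-4-(chloromethyl)benzene
Product: 4 6-[4-(benzyloxy)phenyl]hexane-2,4-dione, via acetylacetone dilithium dianion 3 (not isolated)
Conditions: LiN(iPr)2 (2.2 equiv), THF, 0 °C, 30 min; 2 (0.95 equiv), 0 °C to rt; 1 M aq. HCl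
Reagents that add atoms: none
Why: Terminal (γ) alkylation of a β-diketone dianion, in which the last-formed and most basic methyl carbanion of 3 is the only site that displaces the benzylic chloride (SN2), so one arm of acetylacetone is extended; no stereocentre is formed.

Step 2
Reactants: 5 3,4-dihydroxy-5-methoxybenzaldehyde (5-hydroxyvanillin)
Product: 6 3,4-bis(benzyloxy)-5-methoxybenzaldehyde
Conditions: BnBr (2.3 equiv), K2CO3 (3 equiv), DMF, 60 °C
Reagents that add atoms: benzyl bromide, BrCc1ccccc1
Why: Williamson ether synthesis of both phenols, so that the catechol can neither bind boron nor oxidise in step 3, with benzyl groups that leave in the hydrogenation of step 4 at no extra step.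

Step 3
Reactants: 4 6-[4-(benzyloxy)phenyl]hexane-2,4-dione; 6 3,4-bis(benzyloxy)-5-methoxybenzaldehyde
Product: 9 (1E)-1-[3,4-bis(benzyloxy)-5-methoxyphenyl]-7-[4-(benzyloxy)phenyl]hept-1-ene-3,5-dione, via dibutoxyboron chelate of the diketone 7 (not isolated), via dibutoxyboron chelate of the enedione 8 (not isolated)
Conditions: B(OBu)3 (1.2 equiv), B2O3 (0.5 equiv), EtOAc, 60 °C; 6 (0.95 equiv), n-BuNH2 (0.3 equiv, slow addition), 70 °C; then 1 M aq. HCl, 55 °C
Reagents that add atoms: none
Why: Pabon condensation (boron-chelate-directed aldol condensation), in which chelate 7 masks the central CH2 and reacts at its terminal methyl rather than the more hindered C5 methylene (as in dehydrogingerdione syntheses) to give the conjugated E-alkene, and acid hydrolysis of 8 frees the diketone.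

Step 4
Reactants: 9 (1E)-1-[3,4-bis(benzyloxy)-5-methoxyphenyl]-7-[4-(benzyloxy)phenyl]hept-1-ene-3,5-dione
Product: 10 1-(3,4-dihydroxy-5-methoxyphenyl)-7-(4-hydroxyphenyl)heptane-3,5-dione
Conditions: H2 (1 atm), 10% Pd/C, EtOAc/MeOH (1:1), rt; filtered under Ar
Reagents that add atoms: none
Why: Heterogeneous catalytic hydrogenation with O-benzyl hydrogenolysis, in which Pd/C saturates the conjugated alkene and cleaves the three aryl benzyl ethers in one operation while the enolised β-diketone is untouched at room temperature; no stereocentre is formed.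

Step 5
Reactants: 10 1-(3,4-dihydroxy-5-methoxyphenyl)-7-(4-hydroxyphenyl)heptane-3,5-dione
Product: 11 (3S,5S)-1-(3,4-dihydroxy-5-methoxyphenyl)-7-(4-hydroxyphenyl)heptane-3,5-diol
Conditions: RuCl2[(S)-BINAP](dmf)n (1 mol %), H2 (60 atm), degassed MeOH, 50 °C
Reagents that add atoms: none
Why: Noyori asymmetric hydrogenation of a β-diketone, in which each carbonyl is reduced through its ruthenium chelate under control of (S)-BINAP to give the anti (3S,5S) diol (the sense in which (S)-BINAP gives (S,S)-pentane-2,4-diol from acetylacetone), and wrongly reduced first-stage material ends up as the separable syn diol so the ee of the anti diol is amplified.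

Step 6
Reactants: 11 (3S,5S)-1-(3,4-dihydroxy-5-methoxyphenyl)-7-(4-hydroxyphenyl)heptane-3,5-diol
Product: 14 (2S,4R,6S)-2-(3,4-dihydroxy-5-methoxyphenyl)-6-[2-(4-hydroxyphenyl)ethyl]oxan-4-ol, via ring-A ortho-quinone 12 (not isolated), via para-quinone methide 13 (not isolated)
Conditions: Ag2O (1.0 equiv), 4 Å MS, MeCN (0.01 M), 0 °C, dark, 20 min; filter (Celite, Ar); (PhO)2P(O)OH (10 mol %), 0 °C to rt
Reagents that add atoms: none
Why: Proposed new method: Ag2O oxidises only the catechol of ring A to ortho-quinone 12 (the monophenol of ring B and the secondary alcohols are inert to it), the phosphoric acid diester shuttles a benzylic proton so that 12 tautomerises to the 2-hydroxy-6-methoxy para-quinone methide 13 (ring attack by the C3 hydroxyl is disfavoured because the 3'-methoxy group turns the only free 1,4-position into an enol-ether carbon, and that hydroxyl could otherwise only form an oxetane), and the C5 hydroxyl then closes the oxane by 6-exo oxa-1,6-addition through a chair with the C3 hydroxyl, the C5 side chain and the aryl group all equatorial, which rearomatises the catechol and sets C2 as S (2,6-cis), with acid-mediated reversal through 13 funnelling any C2 epimer to the all-equatorial product; the closest known reaction types are the ortho-quinone to para-quinone methide isomerisation of 4-alkylcatechols and Brønsted acid catalysed 1,6-additions of O-nucleophiles to para-quinone methides, which have not been combined as an intramolecular benzylic C–H etherification of an unprotected polyphenol polyol.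

**Compound list**

1 | pentane-2,4-dione (acetylacetone) | CC(=O)CC(C)=O | starting material
2 | 1-(benzyloxy)-4-(chloromethyl)benzene (4-benzyloxybenzyl chloride) | ClCc1ccc(OCc2ccccc2)cc1 | starting material
3 | acetylacetone dilithium dianion (dilithium penta-1,3-diene-2,4-bis(olate); not isolated) | C=C([O-])C=C(C)[O-].[Li+].[Li+] | intermediate
4 | 6-[4-(benzyloxy)phenyl]hexane-2,4-dione | CC(=O)CC(=O)CCc1ccc(OCc2ccccc2)cc1 | intermediate
5 | 3,4-dihydroxy-5-methoxybenzaldehyde (5-hydroxyvanillin) | COc1cc(C=O)cc(O)c1O | starting material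
6 | 3,4-bis(benzyloxy)-5-methoxybenzaldehyde | COc1cc(C=O)cc(OCc2ccccc2)c1OCc1ccccc1 | intermediate
7 | dibutoxyboron chelate of diketone 4 (six-membered B(OBu)2 diketonate ring; not isolated) | CCCCO[B-]1(OCCCC)OC(C)=CC(CCc2ccc(OCc3ccccc3)cc2)=[O+]1 | intermediate
8 | dibutoxyboron chelate of enedione 9 (B(OBu)2 on both diketonate oxygens, E-alkene; not isolated) | COc1cc(/C=C/C2=CC(CCc3ccc(OCc4ccccc4)cc3)=[O+][B-](OCCCC)(OCCCC)O2)cc(OCc2ccccc2)c1OCc1ccccc1 | intermediate
9 | (1E)-1-[3,4-bis(benzyloxy)-5-methoxyphenyl]-7-[4-(benzyloxy)phenyl]hept-1-ene-3,5-dione (drawn as diketone, exists as enol) | COc1cc(/C=C/C(=O)CC(=O)CCc2ccc(OCc3ccccc3)cc2)cc(OCc2ccccc2)c1OCc1ccccc1 | intermediate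
10 | 1-(3,4-dihydroxy-5-methoxyphenyl)-7-(4-hydroxyphenyl)heptane-3,5-dione | COc1cc(CCC(=O)CC(=O)CCc2ccc(O)cc2)cc(O)c1O | intermediate
11 | (3S,5S)-1-(3,4-dihydroxy-5-methoxyphenyl)-7-(4-hydroxyphenyl)heptane-3,5-diol | COc1cc(CC[C@H](O)C[C@H](CCc2ccc(O)cc2)O)cc(O)c1O | intermediate
12 | 5-[(3S,5S)-3,5-dihydroxy-7-(4-hydroxyphenyl)heptyl]-3-methoxycyclohexa-3,5-diene-1,2-dione (ring-A ortho-quinone; not isolated) | COC1=CC(CC[C@H](O)C[C@H](CCc2ccc(O)cc2)O)=CC(=O)C1=O | intermediate
13 | 4-[(3S,5S)-3,5-dihydroxy-7-(4-hydroxyphenyl)heptylidene]-2-hydroxy-6-methoxycyclohexa-2,5-dien-1-one (para-quinone methide; not isolated) | COC1=CC(=CC[C@H](O)C[C@H](CCc2ccc(O)cc2)O)C=C(O)C1=O | intermediate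
14 | (2S,4R,6S)-2-(3,4-dihydroxy-5-methoxyphenyl)-6-[2-(4-hydroxyphenyl)ethyl]oxan-4-ol (all-cis) | COc1cc([C@@H]2C[C@H](O)C[C@H](CCc3ccc(O)cc3)O2)cc(O)c1O | target

**Step count and risks**

Total steps: 6 (steps 1 and 2 run in parallel). Longest linear sequence: 5 steps (1 or 2, then 3, 4, 5, 6).

Step 6 (the new oxidative etherification) is the most likely to fail. The ortho-quinone may isomerise too slowly and couple with unreacted catechol, the product catechol may be over-oxidised, or the quinone methide may slip to the styrene. The fallback uses known chemistry and replaces C–H oxidation by a redox-neutral SN1 ring closure at a benzylic alcohol; it sets out from 4 and 6 and comes back at 14. Diketone 4 is deprotonated twice with LiN(iPr)2 to its terminal dilithium dianion F1, which adds to aldehyde 6 at −78 °C to give 1-[3,4-bis(benzyloxy)-5-methoxyphenyl]-7-[4-(benzyloxy)phenyl]-1-hydroxyheptane-3,5-dione F2, racemic at C1. RuCl2[(S)-BINAP](dmf)n and H2 reduce the diketone to (1RS,3R,5S)-1-[3,4-bis(benzyloxy)-5-methoxyphenyl]-7-[4-(benzyloxy)phenyl]heptane-1,3,5-triol F3. TsOH (5 mol %) in CH2Cl2 ionises the electron-rich benzylic alcohol and the C5 hydroxyl closes the ring stereoconvergently to (2S,4R,6S)-2-[3,4-bis(benzyloxy)-5-methoxyphenyl]-6-{2-[4-(benzyloxy)phenyl]ethyl}oxan-4-ol F4. H2 over Pd/C in EtOAc, stopped after three equivalents, removes the benzyl groups and gives 14.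

Step 5 (Noyori hydrogenation of an unprotected catechol) is the second risk. The catechol may bind ruthenium and stall the catalyst, or the anti-selectivity and ee may fall below those of simple dialkyl diketones. The fallback keeps the benzyl ethers through the asymmetric step; it sets out from 9 and comes back at 11. The alkene alone is hydrogenated (H2, Pd/C poisoned with Ph2S, EtOAc) to 1-[3,4-bis(benzyloxy)-5-methoxyphenyl]-7-[4-(benzyloxy)phenyl]heptane-3,5-dione F5. The same ruthenium catalyst then gives (3S,5S)-1-[3,4-bis(benzyloxy)-5-methoxyphenyl]-7-[4-(benzyloxy)phenyl]heptane-3,5-diol F6, and H2 over unpoisoned Pd/C frees the three phenols to give 11.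

Step 3 (Pabon condensation on an unsymmetrical diketone) is the third risk. Condensation at the C5 methylene, double condensation, or a low yield with the hindered aldehyde are possible. The fallback changes the disconnection to an acylation at C3–C4; it sets out from 6 and comes back at 9. Claisen–Schmidt condensation of 6 with acetone (aq. NaOH) gives (3E)-4-[3,4-bis(benzyloxy)-5-methoxyphenyl]but-3-en-2-one F7. LiN(SiMe3)2 (2.2 equiv, THF, −78 °C) converts it into lithium (3E)-4-[3,4-bis(benzyloxy)-5-methoxyphenyl]buta-1,3-dien-2-olate F8, which undergoes Claisen condensation with commercial methyl 3-[4-(benzyloxy)phenyl]propanoate to give 9 after acidic work-up.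

**Further compounds**

F1 | step 6 | dilithium 6-[4-(benzyloxy)phenyl]hexa-1,3-diene-2,4-bis(olate) (terminal dianion of 4) | C=C([O-])C=C([O-])CCc1ccc(OCc2ccccc2)cc1.[Li+].[Li+]
F2 | step 6 | 1-[3,4-bis(benzyloxy)-5-methoxyphenyl]-7-[4-(benzyloxy)phenyl]-1-hydroxyheptane-3,5-dione (racemic at C1) | COc1cc(C(O)CC(=O)CC(=O)CCc2ccc(OCc3ccccc3)cc2)cc(OCc2ccccc2)c1OCc1ccccc1
F3 | step 6 | (1RS,3R,5S)-1-[3,4-bis(benzyloxy)-5-methoxyphenyl]-7-[4-(benzyloxy)phenyl]heptane-1,3,5-triol | COc1cc(C(O)C[C@H](O)C[C@H](CCc2ccc(OCc3ccccc3)cc2)O)cc(OCc2ccccc2)c1OCc1ccccc1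
F4 | step 6 | (2S,4R,6S)-2-[3,4-bis(benzyloxy)-5-methoxyphenyl]-6-{2-[4-(benzyloxy)phenyl]ethyl}oxan-4-ol | COc1cc([C@@H]2C[C@H](O)C[C@H](CCc3ccc(OCc4ccccc4)cc3)O2)cc(OCc2ccccc2)c1OCc1ccccc1
F5 | step 5 | 1-[3,4-bis(benzyloxy)-5-methoxyphenyl]-7-[4-(benzyloxy)phenyl]heptane-3,5-dione | COc1cc(CCC(=O)CC(=O)CCc2ccc(OCc3ccccc3)cc2)cc(OCc2ccccc2)c1OCc1ccccc1
F6 | step 5 | (3S,5S)-1-[3,4-bis(benzyloxy)-5-methoxyphenyl]-7-[4-(benzyloxy)phenyl]heptane-3,5-diol | COc1cc(CC[C@H](O)C[C@H](CCc2ccc(OCc3ccccc3)cc2)O)cc(OCc2ccccc2)c1OCc1ccccc1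
F7 | step 3 | (3E)-4-[3,4-bis(benzyloxy)-5-methoxyphenyl]but-3-en-2-one | COc1cc(/C=C/C(C)=O)cc(OCc2ccccc2)c1OCc1ccccc1
F8 | step 3 | lithium (3E)-4-[3,4-bis(benzyloxy)-5-methoxyphenyl]buta-1,3-dien-2-olate | COc1cc(/C=C/C(=C)[O-])cc(OCc2ccccc2)c1OCc1ccccc1.[Li+]
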